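## Plan

1. Retrosynthesis (ring A = the 4-hydroxy-3,5-dimethoxyphenyl ring, ring B = the benzo ring, ring C = the oxygen heterocycle): both CH2OH groups go back to methyl esters, and the C5–vinyl bond on ring B is cut as a Heck disconnection. The C3–C3a bond is then cut by a retro-Wolff step that re-expands ring C to a 3-diazoflavanone, and last the C2–ring A bond is cut as a conjugate addition to a chromone.
2. Enabling feature: the dihydrofuran ring C (O1, C2, C3, C3a, C7a), with ring A on C2 and a one-carbon branch on C3, is the pyranone ring of a flavanone whose C4 carbonyl carbon has left the ring and become the CH2OH carbon on C3.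
3. Forward order: ring B is brominated, the pyranone ring is annulated (chromone), ring A is added at C2, ring C is contracted from six to five atoms, then the three-carbon chain is joined at C5 and both esters are reduced.
4. Stereochemistry: C2 (S) comes from a rhodium-catalysed asymmetric 1,4-addition. C3 is set relative to C2 by base equilibration to the trans ester, and the E olefin comes from the Heck reaction.

Key step: step 7

Assumption: the antipode of the electron-poor diphosphane MeO-F12-BIPHEP, (6,6'-dimethoxybiphenyl-2,2'-diyl)bis[bis(3,4,5-trifluorophenyl)phosphane], that gives the (2S) flavanone is used in step 5; the sense of induction is to be confirmed on a small scale, since both antipodes are accessible.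

Remark on descriptors: diazoketone 13 and ketene 14 have the same spatial arrangement at C2 as flavanone 11. They are 2R by the CIP rules only because the diazo or ketene carbon outranks the aryl carbon. Likewise C3 changes from S in the esters to R in the target without any change in space.

## Route

Step 1
Reactants: 1 1-(2-hydroxy-3-methoxyphenyl)ethanone
Product: 2 1-(5-bromo-2-hydroxy-3-methoxyphenyl)ethanone
Conditions: NBS (1.05 equiv), MeCN, 0 °C to rt
Reagents that add atoms: N-bromosuccinimide, O=C1CCC(=O)N1Br
Why: Electrophilic aromatic bromination should go para to the free phenol (C5), since both ortho positions are blocked and the ring is far more reactive than the acetyl methyl group under these conditions.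

Step 2
Reactants: 2 1-(5-bromo-2-hydroxy-3-methoxyphenyl)ethanone; 3 N,N-dimethylformamide dimethyl acetal
Product: 5 6-bromo-8-methoxy-4H-chromen-4-one, via enaminone 4 (not isolated)
Conditions: 3 (1.5 equiv), toluene, 95 °C; concentrate; then conc. HCl, CH2Cl2, 40 °C
Reagents that add atoms: none
Why: Enaminone condensation of the methyl ketone with the amide acetal, followed by acid-promoted conjugate addition–elimination of the phenol with loss of dimethylamine, is the standard enaminone route to chromones and builds the pyranone form of ring C.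

Step 3
Reactants: 6 4-bromo-2,6-dimethoxyphenol
Product: 7 5-bromo-1,3-dimethoxy-2-(methoxymethoxy)benzene
Conditions: NaH (1.2 equiv), MOMCl (1.3 equiv), THF/DMF, 0 °C to rt
Reagents that add atoms: chloromethyl methyl ether, COCCl
Why: Williamson-type O-alkylation of the hindered sodium phenoxide installs a MOM acetal that tolerates the organolithium, aqueous hydroxide, amide base and methoxide used later and is removed by mild acid.

Step 4
Reactants: 7 5-bromo-1,3-dimethoxy-2-(methoxymethoxy)benzene
Product: 10 [3,5-dimethoxy-4-(methoxymethoxy)phenyl]boronic acid, via aryllithium 8 (not isolated), via lithium triisopropoxyborate 9 (not isolated)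
Conditions: n-BuLi (1.1 equiv), THF, −78 °C; B(Oi-Pr)3 (1.5 equiv), −78 °C to rt; sat. aq NH4Cl
Reagents that add atoms: triisopropyl borate, CC(C)OB(OC(C)C)OC(C)C; water, O; n-butyllithium, [Li]CCCC (lithium in intermediates 8 and 9 only)
Why: Bromine–lithium exchange at −78 °C, trapping of the aryllithium with the borate and near-neutral hydrolysis is the standard aryllithium borylation, and the mild quench keeps the MOM acetal intact.

Step 5
Reactants: 5 6-bromo-8-methoxy-4H-chromen-4-one; 10 [3,5-dimethoxy-4-(methoxymethoxy)phenyl]boronic acid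
Product: 11 (2S)-6-bromo-2-[3,5-dimethoxy-4-(methoxymethoxy)phenyl]-8-methoxychroman-4-one
Conditions: [RhCl(C2H4)2]2 (1.5 mol%), MeO-F12-BIPHEP (single antipode, 3.3 mol%), aq KOH (20 mol%), 10 (2.5 equiv), toluene/H2O, 20–30 °C
Reagents that add atoms: none
Why: In this Hayashi–Miyaura asymmetric conjugate addition the aryl–rhodium species formed by transmetalation should insert the chromone C2=C3 bond on one enantioface under control of the atropisomeric diphosphane, which sets C2 as S, while the low temperature and catalytic hydroxide keep the flavanone from opening to the chalcone and the aryl bromide is left alone by monovalent rhodium.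

Step 6
Reactants: 11 (2S)-6-bromo-2-[3,5-dimethoxy-4-(methoxymethoxy)phenyl]-8-methoxychroman-4-one
Product: 13 (2R)-6-bromo-3-diazo-2-[3,5-dimethoxy-4-(methoxymethoxy)phenyl]-8-methoxychroman-4-one, via 3-trifluoroacetyl flavanone 12 (not isolated)
Conditions: LiN(SiMe3)2 (1.1 equiv), THF, −78 °C; CF3CO2CH2CF3 (1.2 equiv), −78 °C; cold 1 M HCl work-up; then MsN3 (1.5 equiv), Et3N (1.5 equiv), H2O (1 equiv), MeCN, 20 °C, dark
Reagents that add atoms: methanesulfonyl azide, CS(=O)(=O)N=[N+]=[N-]; 2,2,2-trifluoroethyl trifluoroacetate, FC(F)(F)COC(=O)C(F)(F)F (trifluoroacetyl group in intermediate 12 only)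
Why: In this detrifluoroacetylative Regitz diazo transfer the kinetic lithium enolate should be C-acylated at −78 °C before it can expel the ring phenoxide, and the strongly stabilised diketonate then accepts the diazo group with loss of the trifluoroacetyl group, leaving the bonds at C2 untouched.

Step 7
Reactants: 13 (2R)-6-bromo-3-diazo-2-[3,5-dimethoxy-4-(methoxymethoxy)phenyl]-8-methoxychroman-4-one
Product: 16 methyl (2S,3S)-5-bromo-2-[3,5-dimethoxy-4-(methoxymethoxy)phenyl]-7-methoxy-2,3-dihydro-1-benzofuran-3-carboxylate, via ketene 14 (not isolated), via C3-epimeric methyl esters 15 (not isolated)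
Conditions: hν (365 nm LEDs), degassed MeOH/THF, 10–20 °C; then NaOMe (0.3 equiv), 20 °C
Reagents that add atoms: methanol, CO
Why: Excitation of the diazoketone, which ring C locks in the s-Z geometry, should expel N2 while ring B carbon C4a shifts from the carbonyl carbon C4 to the diazo carbon C3 in one concerted event, so that the exocyclic ketene 14 forms and is captured by methanol through its ester enol. The closest known reaction type is the photochemical Wolff ring contraction of cyclic 2-diazoketones, which has been applied to 3-diazochroman-4-ones to give 2,3-dihydrobenzofuran-3-carboxylates. The five-membered ring (O1, C2, C3, C3a, C7a) is not closed by cyclisation but arises by a 1,2-shift ring contraction from six to five atoms, C3–C3a forming as C4–C4a breaks. C2 is a spectator and keeps its spatial arrangement, while the new centre C3, first set by unselective protonation of the ester enol, is driven by catalytic NaOMe to the trans (3S) ester, so it is controlled thermodynamically by the C2 aryl group. The step needs aryl migration to outrun a 1,2-hydride shift from C2 (flavone), carbene O–H insertion into methanol and C–Br homolysis: the s-Z lock with direct, unsensitised excitation favours the concerted path that bypasses a free carbene, and 365 nm light is absorbed by the diazoketone but not by the aryl bromide or the ester product.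

Step 8
Reactants: 16 methyl (2S,3S)-5-bromo-2-[3,5-dimethoxy-4-(methoxymethoxy)phenyl]-7-methoxy-2,3-dihydro-1-benzofuran-3-carboxylate; 17 methyl acrylate
Product: 18 methyl (2S,3S)-2-[3,5-dimethoxy-4-(methoxymethoxy)phenyl]-7-methoxy-5-[(E)-3-methoxy-3-oxoprop-1-en-1-yl]-2,3-dihydro-1-benzofuran-3-carboxylate
Conditions: Pd(OAc)2 (5 mol%), P(o-tol)3 (10 mol%), NaOAc (1.5 equiv), 17 (3 equiv), DMF, 100 °C
Reagents that add atoms: none
Why: In this Mizoroki–Heck reaction, oxidative addition of the aryl bromide to zerovalent palladium, syn insertion of the acrylate and syn β-hydride elimination should give the E cinnamate, and the weak acetate base can at most re-equilibrate C3 toward the trans isomer already in hand.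

Step 9
Reactants: 18 methyl (2S,3S)-2-[3,5-dimethoxy-4-(methoxymethoxy)phenyl]-7-methoxy-5-[(E)-3-methoxy-3-oxoprop-1-en-1-yl]-2,3-dihydro-1-benzofuran-3-carboxylate
Product: 19 methyl (2S,3S)-2-(4-hydroxy-3,5-dimethoxyphenyl)-7-methoxy-5-[(E)-3-methoxy-3-oxoprop-1-en-1-yl]-2,3-dihydro-1-benzofuran-3-carboxylate
Conditions: HCl (1.25 M in MeOH), 20–40 °C
Reagents that add atoms: none
Why: Acid-catalysed acetal exchange removes the MOM group at the acid-tolerant diester stage, before the acid-sensitive cinnamyl alcohol exists, and the electron-withdrawing C3 ester disfavours ionisation of the benzylic C2–O bond.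

Step 10
Reactants: 19 methyl (2S,3S)-2-(4-hydroxy-3,5-dimethoxyphenyl)-7-methoxy-5-[(E)-3-methoxy-3-oxoprop-1-en-1-yl]-2,3-dihydro-1-benzofuran-3-carboxylate
Product: 20 4-[(2S,3R)-3-(hydroxymethyl)-5-[(E)-3-hydroxyprop-1-en-1-yl]-7-methoxy-2,3-dihydro-1-benzofuran-2-yl]-2,6-dimethoxyphenol
Conditions: i-Bu2AlH (7 equiv), CH2Cl2/THF, −78 to −20 °C; aq KNaC4H4O6 work-up
Reagents that add atoms: none
Why: Hydride reduction with i-Bu2AlH should take the conjugated ester 1,2 to the E allylic alcohol and the C3 ester to the hydroxymethyl group, with excess reagent covering the free phenol and the low temperature leaving C2 and C3 untouched.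

## Compound list

1 | 1-(2-hydroxy-3-methoxyphenyl)ethanone | CC(=O)c1cccc(OC)c1O | starting material
2 | 1-(5-bromo-2-hydroxy-3-methoxyphenyl)ethanone | CC(=O)c1cc(Br)cc(OC)c1O | intermediate
3 | N,N-dimethylformamide dimethyl acetal | CN(C)C(OC)OC | starting material
4 | (E)-1-(5-bromo-2-hydroxy-3-methoxyphenyl)-3-(dimethylamino)prop-2-en-1-one (not isolated) | CN(C)/C=C/C(=O)c1cc(Br)cc(OC)c1O | intermediate
5 | 6-bromo-8-methoxy-4H-chromen-4-one | COc1cc(Br)cc2c(=O)ccoc12 | intermediate
6 | 4-bromo-2,6-dimethoxyphenol | COc1cc(Br)cc(OC)c1O | starting material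
7 | 5-bromo-1,3-dimethoxy-2-(methoxymethoxy)benzene | COCOc1c(OC)cc(Br)cc1OC | intermediate
8 | [3,5-dimethoxy-4-(methoxymethoxy)phenyl]lithium (not isolated) | COCOc1c(OC)cc([Li])cc1OC | intermediate
9 | lithium [3,5-dimethoxy-4-(methoxymethoxy)phenyl]tri(propan-2-yloxy)borate (not isolated) | [Li+].COCOc1c(OC)cc([B-](OC(C)C)(OC(C)C)OC(C)C)cc1OC | intermediate
10 | [3,5-dimethoxy-4-(methoxymethoxy)phenyl]boronic acid | COCOc1c(OC)cc(B(O)O)cc1OC | intermediate
11 | (2S)-6-bromo-2-[3,5-dimethoxy-4-(methoxymethoxy)phenyl]-8-methoxychroman-4-one | COc1cc([C@H]2Oc3c(OC)cc(Br)cc3C(=O)C2)cc(OC)c1OCOC | intermediate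
12 | (2S)-6-bromo-2-[3,5-dimethoxy-4-(methoxymethoxy)phenyl]-8-methoxy-3-(trifluoroacetyl)chroman-4-one, keto–enol mixture, C3 undefined (not isolated) | COc1cc([C@H]2Oc3c(OC)cc(Br)cc3C(=O)C2C(=O)C(F)(F)F)cc(OC)c1OCOC | intermediate
13 | (2R)-6-bromo-3-diazo-2-[3,5-dimethoxy-4-(methoxymethoxy)phenyl]-8-methoxychroman-4-one | COc1cc([C@H]2Oc3c(OC)cc(Br)cc3C(=O)C2=[N+]=[N-])cc(OC)c1OCOC | intermediate
14 | (2R)-5-bromo-2-[3,5-dimethoxy-4-(methoxymethoxy)phenyl]-7-methoxy-3-(oxomethylidene)-2,3-dihydro-1-benzofuran, the ketene (not isolated) | COc1cc([C@H]2Oc3c(OC)cc(Br)cc3C2=C=O)cc(OC)c1OCOC | intermediate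
15 | methyl (2S)-5-bromo-2-[3,5-dimethoxy-4-(methoxymethoxy)phenyl]-7-methoxy-2,3-dihydro-1-benzofuran-3-carboxylate, mixture of C3 epimers (not isolated) | COc1cc([C@H]2Oc3c(OC)cc(Br)cc3C2C(=O)OC)cc(OC)c1OCOC | intermediate
16 | methyl (2S,3S)-5-bromo-2-[3,5-dimethoxy-4-(methoxymethoxy)phenyl]-7-methoxy-2,3-dihydro-1-benzofuran-3-carboxylate (trans) | COc1cc([C@H]2Oc3c(OC)cc(Br)cc3[C@@H]2C(=O)OC)cc(OC)c1OCOC | intermediate
17 | methyl acrylate | C=CC(=O)OC | starting material
18 | methyl (2S,3S)-2-[3,5-dimethoxy-4-(methoxymethoxy)phenyl]-7-methoxy-5-[(E)-3-methoxy-3-oxoprop-1-en-1-yl]-2,3-dihydro-1-benzofuran-3-carboxylate | COc1cc([C@H]2Oc3c(OC)cc(/C=C/C(=O)OC)cc3[C@@H]2C(=O)OC)cc(OC)c1OCOC | intermediate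
19 | methyl (2S,3S)-2-(4-hydroxy-3,5-dimethoxyphenyl)-7-methoxy-5-[(E)-3-methoxy-3-oxoprop-1-en-1-yl]-2,3-dihydro-1-benzofuran-3-carboxylate | COc1cc([C@H]2Oc3c(OC)cc(/C=C/C(=O)OC)cc3[C@@H]2C(=O)OC)cc(OC)c1O | intermediate
20 | 4-[(2S,3R)-3-(hydroxymethyl)-5-[(E)-3-hydroxyprop-1-en-1-yl]-7-methoxy-2,3-dihydro-1-benzofuran-2-yl]-2,6-dimethoxyphenol (trans) | COc1cc([C@H]2Oc3c(OC)cc(/C=C/CO)cc3[C@@H]2CO)cc(OC)c1O | target

## Step count

Total steps: 10. Longest linear sequence: 8 steps (steps 1, 2, 5, 6, 7, 8, 9, 10; the branch through steps 3 and 4 that joins at step 5 is equally long).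

## Steps most likely to fail

**Step 6 (diazo transfer).** The C3 enolate may expel the ring phenoxide, before or after acylation. That opens ring C to the chalcone and erodes the C2 configuration on reclosure. The diazoketone may also lose N2 with a hydride shift on handling. The fallback sets out from 11, returns to the route at 13 and avoids a free enolate. Soft enolisation with Me3SiOTf and Et3N in CH2Cl2 at 0 °C should give the silyl enol ether (2S)-6-bromo-2-[3,5-dimethoxy-4-(methoxymethoxy)phenyl]-8-methoxy-4-(trimethylsilyloxy)-2H-chromene F1. Nitrosation with NOCl in CH2Cl2 at −20 °C should give the oximino ketone (2R)-6-bromo-3-(hydroxyimino)-2-[3,5-dimethoxy-4-(methoxymethoxy)phenyl]-8-methoxychroman-4-one F2. A Forster reaction with chloramine (aq NH3, NaOCl, 0 °C) should then convert the oxime into diazoketone 13.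

**Step 7 (Wolff ring contraction).** A 1,2-hydride shift from C2 to the carbene carbon, or carbene O–H insertion into methanol, may compete with aryl migration. Retro-oxa-Michael opening may also occur during the methoxide equilibration. The fallback sets out from 11, returns to the route at 20 and triggers the same shift of C4a from C4 to C3 oxidatively, by the known ring contraction of flavanones with a trivalent iodine reagent in trimethyl orthoformate. This needs an acid-stable phenol protecting group.
- MOM removal (HCl, MeOH) should give (2S)-6-bromo-2-(4-hydroxy-3,5-dimethoxyphenyl)-8-methoxychroman-4-one F3.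
- Acetylation (Ac2O, pyridine) should give (2S)-2-(4-acetoxy-3,5-dimethoxyphenyl)-6-bromo-8-methoxychroman-4-one F4.
- PhI(OAc)2 and H2SO4 in HC(OMe)3 at rt should give the trans ester methyl (2S,3S)-2-(4-acetoxy-3,5-dimethoxyphenyl)-5-bromo-7-methoxy-2,3-dihydro-1-benzofuran-3-carboxylate F5. The less electron-rich acetoxy ring A also disfavours the competing shift of ring A that leads to an isoflavone.
- A Heck reaction with 17 under the conditions of step 8 should give methyl (2S,3S)-2-(4-acetoxy-3,5-dimethoxyphenyl)-7-methoxy-5-[(E)-3-methoxy-3-oxoprop-1-en-1-yl]-2,3-dihydro-1-benzofuran-3-carboxylate F6.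
- i-Bu2AlH then reduces both esters and cleaves the aryl acetate to give 20 directly.

**Step 5 (asymmetric 1,4-addition).** Enantioface discrimination may be insufficient, protodeboronation of the electron-rich boronic acid may outrun insertion into the 8-methoxychromone, or the product may ring-open under base. The fallback sets out from 7 and 2, returns to the route at 11 and takes the stereocentre from a resolution.
- Bromine–lithium exchange on 7 and trapping with DMF should give 3,5-dimethoxy-4-(methoxymethoxy)benzaldehyde F7.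
- Claisen–Schmidt condensation with 2 (KOH, EtOH) should give the chalcone (E)-1-(5-bromo-2-hydroxy-3-methoxyphenyl)-3-[3,5-dimethoxy-4-(methoxymethoxy)phenyl]prop-2-en-1-one F8.
- Oxa-Michael cyclisation (NaOAc, EtOH, reflux) should give racemic 6-bromo-2-[3,5-dimethoxy-4-(methoxymethoxy)phenyl]-8-methoxychroman-4-one F9.
- Kinetic resolution by asymmetric transfer hydrogenation (Cp*RhCl[(R,R)-TsDPEN] or its antipode, whichever consumes the 2R ketone, HCO2H/Et3N, EtOAc) should reduce the unwanted enantiomer to the cis alcohol (2R,4R)-6-bromo-2-[3,5-dimethoxy-4-(methoxymethoxy)phenyl]-8-methoxychroman-4-ol F10. Flavanone 11 is left behind and separated by chromatography.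

## Further compounds

F1 | step 6 | (2S)-6-bromo-2-[3,5-dimethoxy-4-(methoxymethoxy)phenyl]-8-methoxy-4-(trimethylsilyloxy)-2H-chromene | COc1cc([C@H]2Oc3c(OC)cc(Br)cc3C(O[Si](C)(C)C)=C2)cc(OC)c1OCOC
F2 | step 6 | (2R)-6-bromo-3-(hydroxyimino)-2-[3,5-dimethoxy-4-(methoxymethoxy)phenyl]-8-methoxychroman-4-one | COc1cc([C@H]2Oc3c(OC)cc(Br)cc3C(=O)C2=NO)cc(OC)c1OCOC
F3 | step 7 | (2S)-6-bromo-2-(4-hydroxy-3,5-dimethoxyphenyl)-8-methoxychroman-4-one | COc1cc([C@H]2Oc3c(OC)cc(Br)cc3C(=O)C2)cc(OC)c1O
F4 | step 7 | (2S)-2-(4-acetoxy-3,5-dimethoxyphenyl)-6-bromo-8-methoxychroman-4-one | COc1cc([C@H]2Oc3c(OC)cc(Br)cc3C(=O)C2)cc(OC)c1OC(C)=O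
F5 | step 7 | methyl (2S,3S)-2-(4-acetoxy-3,5-dimethoxyphenyl)-5-bromo-7-methoxy-2,3-dihydro-1-benzofuran-3-carboxylate | COc1cc([C@H]2Oc3c(OC)cc(Br)cc3[C@@H]2C(=O)OC)cc(OC)c1OC(C)=O
F6 | step 7 | methyl (2S,3S)-2-(4-acetoxy-3,5-dimethoxyphenyl)-7-methoxy-5-[(E)-3-methoxy-3-oxoprop-1-en-1-yl]-2,3-dihydro-1-benzofuran-3-carboxylate | COc1cc([C@H]2Oc3c(OC)cc(/C=C/C(=O)OC)cc3[C@@H]2C(=O)OC)cc(OC)c1OC(C)=O
F7 | step 5 | 3,5-dimethoxy-4-(methoxymethoxy)benzaldehyde | COCOc1c(OC)cc(C=O)cc1OC
F8 | step 5 | (E)-1-(5-bromo-2-hydroxy-3-methoxyphenyl)-3-[3,5-dimethoxy-4-(methoxymethoxy)phenyl]prop-2-en-1-one | COCOc1c(OC)cc(/C=C/C(=O)c2cc(Br)cc(OC)c2O)cc1OC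
F9 | step 5 | racemic 6-bromo-2-[3,5-dimethoxy-4-(methoxymethoxy)phenyl]-8-methoxychroman-4-one | COc1cc(C2Oc3c(OC)cc(Br)cc3C(=O)C2)cc(OC)c1OCOC
F10 | step 5 | (2R,4R)-6-bromo-2-[3,5-dimethoxy-4-(methoxymethoxy)phenyl]-8-methoxychroman-4-ol (cis) | COc1cc([C@@H]2Oc3c(OC)cc(Br)cc3[C@H](O)C2)cc(OC)c1OCOC
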